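**Plan**
1. Retrosynthetic cuts, in order: exocyclic C3′=CHBr (back to a ketone), aryl C–Br (back to the phenol), the C2′ methyl C–H bonds and the O-benzyl group (back to an exocyclic enone), the C2′=CH2 carbon (back to a silyl enol ether), and last the aryl–C1′ bond.
2. Enabling feature: in the cyclopentane the quaternary benzylic carbon C1′ is 1,3 to C3′, the carbon carrying =CHBr (a masked C=O), with the methyl-bearing C2′ between them. The ring is therefore a 3-aryl-3-methylcyclopentanone: C1′ is the β-carbon of 3-methylcyclopent-2-enone and C2′ is the carbon of the enolate that a conjugate arylation creates.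
3. Forward: both rings are bought. They are joined at C1′ by a Cu-catalysed enantioselective conjugate arylation whose aluminium enolate is trapped as a silyl enol ether; then C2′ methylenation, hydrogenation, aryl bromination and bromomethylenation.
4. Stereochemistry: C1′ (R) from the chiral NHC–Cu catalyst; C2′ (R) from hydrogenation anti to the aryl group; the (E)-alkene from the steric course of the Wittig reaction.
5. Helpers: O-benzyl, SiEt3 and CH2NMe2; all are removed inside the sequence without separate deprotection steps.

Key step: step 2

Remark: the target is read as 4-bromo-2-[(1R,2R,3E)-3-(bromomethylidene)-1,2-dimethylcyclopentyl]-5-methylphenol (C2′ methyl cis to the aryl ring, Br on the side of the ring CH2). The antipode of the NHC ligand that gives the (3R) adduct is assumed to be identified in a test run.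

**Step 1**
Reactants: 1 2-bromo-5-methylphenol
Product: 2 2-(benzyloxy)-1-bromo-4-methylbenzene
Conditions: BnBr, K2CO3, DMF, rt
Reagents that add atoms: benzyl bromide, BrCc1ccccc1
Why: Williamson O-alkylation of the phenoxide; the benzyl ether tolerates the Li/Al/Cu chemistry and is removed later in the same hydrogenation that sets C2′, so it needs no deprotection step of its own.

**Step 2**
Reactants: 2 2-(benzyloxy)-1-bromo-4-methylbenzene; 3 3-methylcyclopent-2-en-1-one
Product: 7 {[(3R)-3-[2-(benzyloxy)-4-methylphenyl]-3-methylcyclopent-1-en-1-yl]oxy}triethylsilane, via aryllithium 4 (not isolated), via arylalane 5 (not isolated), via aluminium enolate 6 (not isolated)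
Conditions: (i) n-BuLi, Et2O, −78 °C; Me2AlCl, −78 °C → rt; (ii) 3, chiral bidentate sulfonate-NHC·Ag(I) complex (2.5 mol %), Cu(OTf)2 (5 mol %), THF, −30 °C; (iii) Et3SiOTf, −78 → 0 °C
Reagents that add atoms: triethylsilyl trifluoromethanesulfonate, CC[Si](CC)(CC)OS(=O)(=O)C(F)(F)F (SiEt3 in 7); for the non-isolated intermediates only: n-butyllithium, [Li]CCCC (Li in 4) and dimethylaluminium chloride, C[Al](C)Cl (AlMe2 in 5 and 6)
Why: Br/Li exchange and transmetalation give arylalane 5, whose aryl group passes to the chiral NHC–Cu(I) centre; the aryl–copper species binds the enone π-face, adds at the β-carbon (Cu(III) enolate) and reductively eliminates to forge the Ar–C bond at the fully substituted carbon, leaving dimethylaluminium enolate 6, which Et3SiOTf silylates on oxygen. The closest known reaction type is the NHC–Cu-catalysed enantioselective conjugate addition of aryl(dimethyl)aluminium reagents, including ortho-substituted aryl groups, to β-alkyl cyclopentenones, with silyl triflate capture of the aluminium enolate. No ring is closed in this step. The new quaternary stereocentre (3R) is set under catalyst control, the bidentate sulfonate-NHC ligand on copper selecting one enantiotopic face of the flat enone. The step needs 1,4- over 1,2-addition, aryl over methyl transfer and a single enolate regioisomer: copper catalysis secures the first, the faster transmetalation of the sp2 aryl group the second, and the third is inherent because conjugate addition places the enolate double bond between C1 and C2, next to the new quaternary carbon. The bulky ortho-benzyloxy group is the main departure from the closest cases, so the arylalane should be used in excess.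

**Step 3**
Reactants: 7 {[(3R)-3-[2-(benzyloxy)-4-methylphenyl]-3-methylcyclopent-1-en-1-yl]oxy}triethylsilane
Product: 10 (3S)-3-[2-(benzyloxy)-4-methylphenyl]-3-methyl-2-methylidenecyclopentan-1-one, via Mannich base 8 (not isolated), via methiodide 9 (not isolated)
Conditions: Me2N+=CH2 I−, CH2Cl2, rt; 1 M aq NaOH wash; MeI, Et2O, rt; DBU, CH2Cl2, rt
Reagents that add atoms: N,N-dimethylmethyleneiminium iodide (Eschenmoser's salt), C=[N+](C)C.[I-] (CH2 in 10); for the non-isolated intermediate 9 only: iodomethane, CI
Why: Mannich reaction of the regiodefined silyl enol ether puts the one-carbon unit on C2 only, and quaternisation followed by E1cB loss of trimethylamine (α-methylenation sequence) should give the exocyclic enone, which cannot isomerise into the ring because C3 is quaternary; the C2 stereocentre of 8 is erased, and the descriptor at C3 becomes S only because C2 now outranks the aryl carbon.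

**Step 4**
Reactants: 10 (3S)-3-[2-(benzyloxy)-4-methylphenyl]-3-methyl-2-methylidenecyclopentan-1-one
Product: 11 (2R,3R)-3-(2-hydroxy-4-methylphenyl)-2,3-dimethylcyclopentan-1-one
Conditions: H2 (1 atm), 10 % Pd/C, EtOAc, rt
Reagents that add atoms: none
Why: heterogeneous hydrogenation should deliver hydrogen to the exocyclic C=C from the face anti to the bulky ortho-substituted aryl group on the neighbouring quaternary carbon (the face of the C3 methyl), so the new C2 methyl ends cis to the aryl ring (2R) under neutral, non-epimerising conditions, while the same catalyst hydrogenolyses the benzyl ether before any aryl bromide is present.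

**Step 5**
Reactants: 11 (2R,3R)-3-(2-hydroxy-4-methylphenyl)-2,3-dimethylcyclopentan-1-one
Product: 12 (2R,3R)-3-(5-bromo-2-hydroxy-4-methylphenyl)-2,3-dimethylcyclopentan-1-one
Conditions: NBS (1.0 equiv), MeCN, 0 °C, dark
Reagents that add atoms: N-bromosuccinimide, O=C1CCC(=O)N1Br
Why: electrophilic aromatic bromination of the free phenol should go para to OH (also ortho to the ring methyl), because one ortho position is occupied and the other is squeezed between OH and CH3; the ketone does not enolise under these neutral conditions.

**Step 6**
Reactants: 12 (2R,3R)-3-(5-bromo-2-hydroxy-4-methylphenyl)-2,3-dimethylcyclopentan-1-one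
Product: 15 4-bromo-2-[(1R,2R,3E)-3-(bromomethylidene)-1,2-dimethylcyclopentyl]-5-methylphenol, via ketone phenolate 13 (not isolated), via product phenolate 14 (not isolated)
Conditions: KOtBu (1.0 equiv), THF, −78 °C; then added to Ph3P=CHBr (from Ph3P+CH2Br Br−, KOtBu, 3 equiv each, THF, −78 °C); −78 °C → rt; AcOH, H2O
Reagents that add atoms: (bromomethyl)triphenylphosphonium bromide, BrC[P+](c1ccccc1)(c1ccccc1)c1ccccc1.[Br-] (CHBr in 15); for the non-isolated intermediates 13 and 14 only: potassium tert-butoxide, CC(C)(C)[O-].[K+]
Why: Wittig bromomethylenation, with the phenol masked in the flask as its phenolate so that it cannot protonate the ylide; bromine should orient towards the unsubstituted ring CH2 and away from the C2 methyl group, favouring the (E)-alkene, and the low temperature with no excess free base limits enolisation towards the hindered C2–H.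

**Compound list**
1 | 2-bromo-5-methylphenol | Cc1ccc(Br)c(O)c1 | starting material
2 | 2-(benzyloxy)-1-bromo-4-methylbenzene | Cc1ccc(Br)c(OCc2ccccc2)c1 | intermediate
3 | 3-methylcyclopent-2-en-1-one | CC1=CC(=O)CC1 | starting material
4 | [2-(benzyloxy)-4-methylphenyl]lithium | [Li]c1ccc(C)cc1OCc1ccccc1 | intermediate (not isolated)
5 | [2-(benzyloxy)-4-methylphenyl]dimethylaluminium | C[Al](C)c1ccc(C)cc1OCc1ccccc1 | intermediate (not isolated)
6 | dimethylaluminium (3R)-3-[2-(benzyloxy)-4-methylphenyl]-3-methylcyclopent-1-en-1-olate | Cc1ccc([C@]2(C)CCC(O[Al](C)C)=C2)c(OCc2ccccc2)c1 | intermediate (not isolated)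
7 | {[(3R)-3-[2-(benzyloxy)-4-methylphenyl]-3-methylcyclopent-1-en-1-yl]oxy}triethylsilane | Cc1ccc([C@]2(C)CCC(O[Si](CC)(CC)CC)=C2)c(OCc2ccccc2)c1 | intermediate
8 | (3R)-3-[2-(benzyloxy)-4-methylphenyl]-2-[(dimethylamino)methyl]-3-methylcyclopentan-1-one (C2 epimers; C2 is lost in the same step) | Cc1ccc([C@]2(C)CCC(=O)C2CN(C)C)c(OCc2ccccc2)c1 | intermediate (not isolated)
9 | {[(2R)-2-[2-(benzyloxy)-4-methylphenyl]-2-methyl-5-oxocyclopentyl]methyl}trimethylammonium iodide (C1 epimers) | Cc1ccc([C@]2(C)CCC(=O)C2C[N+](C)(C)C)c(OCc2ccccc2)c1.[I-] | intermediate (not isolated)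
10 | (3S)-3-[2-(benzyloxy)-4-methylphenyl]-3-methyl-2-methylidenecyclopentan-1-one | Cc1ccc([C@]2(C)CCC(=O)C2=C)c(OCc2ccccc2)c1 | intermediate
11 | (2R,3R)-3-(2-hydroxy-4-methylphenyl)-2,3-dimethylcyclopentan-1-one | Cc1ccc([C@]2(C)CCC(=O)[C@@H]2C)c(O)c1 | intermediate
12 | (2R,3R)-3-(5-bromo-2-hydroxy-4-methylphenyl)-2,3-dimethylcyclopentan-1-one | Cc1cc(O)c([C@]2(C)CCC(=O)[C@@H]2C)cc1Br | intermediate
13 | potassium 4-bromo-2-[(1R,2R)-1,2-dimethyl-3-oxocyclopentyl]-5-methylphenolate | Cc1cc([O-])c([C@]2(C)CCC(=O)[C@@H]2C)cc1Br.[K+] | intermediate (not isolated)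
14 | potassium 4-bromo-2-[(1R,2R,3E)-3-(bromomethylidene)-1,2-dimethylcyclopentyl]-5-methylphenolate | Cc1cc([O-])c([C@]2(C)CC/C(=C\Br)[C@@H]2C)cc1Br.[K+] | intermediate (not isolated)
15 | 4-bromo-2-[(1R,2R,3E)-3-(bromomethylidene)-1,2-dimethylcyclopentyl]-5-methylphenol | Cc1cc(O)c([C@]2(C)CC/C(=C\Br)[C@@H]2C)cc1Br | target

**Step count**
Total steps: 6. Longest linear sequence: 6 steps (1 → 2 → 7 → 10 → 11 → 12 → 15).

**Steps most likely to fail**

Step 6 (bromomethylenation). The hindered ketone may be enolised by the basic ylide so that conversion stalls, base may epimerise C2 to the more stable 2,3-cis-dimethyl ketone, or E/Z control may be imperfect. The fallback sets out from 12 and comes back at 15. The phenol would be silylated (TBSCl, imidazole, DMF) to the tert-butyldimethylsilyl ether F1. Non-basic Takai–Lombardo methylenation (Zn, CH2Br2, TiCl4, THF/CH2Cl2, 0 °C), which does not enolise ketones, should give the exocyclic methylene compound F2. Cross-metathesis with vinylboronic acid pinacol ester (second-generation Ru–NHC catalyst, CH2Cl2, 40 °C) is expected to give, under thermodynamic control, the (E)-alkenylboronate F3 with boron away from the C2′ methyl group. Copper(II) bromide in aqueous methanol should replace boron by bromine with retention to give the silyl ether of the target F4, and TBAF in THF then gives 15.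

Step 2 (conjugate arylation). Aryl transfer from the hindered ortho-substituted arylalane may be slow, methyl transfer may compete, enantioselectivity may erode, or the enolate may lose its regiochemistry by proton transfer before silylation. The fallback sets out from 2 and comes back at 7; it makes the aryl–carbon bond by a simple 1,2-addition and builds the quaternary centre by transferring the small methyl group instead. Aryllithium 4, made from 2 as before, would be added to commercial 3-ethoxycyclopent-2-en-1-one F5. Acidic work-up of the tertiary carbinol F6 (Stork–Danheiser transposition) should give the β-aryl enone F7. Cu-catalysed enantioselective conjugate addition of Me3Al (same ligand class, antipode chosen for the required face) would then give the same aluminium enolate 6, which is silylated with Et3SiOTf to 7.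

Step 4 (hydrogenation). Facial selectivity of hydrogen delivery to the exocyclic alkene may be poor or reversed, giving the C2 epimer. The fallback sets out from 7 and comes back at 11; it reverses the order of introduction at C2 so that the same facial bias works for the target. Silyl enol ether 7 would be cleaved with MeLi (THF, 0 °C) to the lithium enolate F8, which is C-methylated with MeI to the benzyl ether ketone F9, the methyl group entering on the face that hydrogen preferred. Hydrogenolysis (H2, Pd/C, EtOAc) then gives 11; without a useful bias the epimers would be separated at this stage.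

**Further compounds**
F1 | step 6 | (2R,3R)-3-{5-bromo-2-[(tert-butyldimethylsilyl)oxy]-4-methylphenyl}-2,3-dimethylcyclopentan-1-one | Cc1cc(O[Si](C)(C)C(C)(C)C)c([C@]2(C)CCC(=O)[C@@H]2C)cc1Br
F2 | step 6 | {4-bromo-2-[(1R,2S)-1,2-dimethyl-3-methylidenecyclopentyl]-5-methylphenoxy}(tert-butyl)dimethylsilane | Cc1cc(O[Si](C)(C)C(C)(C)C)c([C@]2(C)CCC(=C)[C@@H]2C)cc1Br
F3 | step 6 | 2-{(E)-[(2S,3R)-3-{5-bromo-2-[(tert-butyldimethylsilyl)oxy]-4-methylphenyl}-2,3-dimethylcyclopentylidene]methyl}-4,4,5,5-tetramethyl-1,3,2-dioxaborolane | Cc1cc(O[Si](C)(C)C(C)(C)C)c([C@]2(C)CC/C(=C\B3OC(C)(C)C(C)(C)O3)[C@@H]2C)cc1Br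
F4 | step 6 | {4-bromo-2-[(1R,2R,3E)-3-(bromomethylidene)-1,2-dimethylcyclopentyl]-5-methylphenoxy}(tert-butyl)dimethylsilane | Cc1cc(O[Si](C)(C)C(C)(C)C)c([C@]2(C)CC/C(=C\Br)[C@@H]2C)cc1Br
F5 | step 2 | 3-ethoxycyclopent-2-en-1-one (commercial) | CCOC1=CC(=O)CC1
F6 | step 2 | 1-[2-(benzyloxy)-4-methylphenyl]-3-ethoxycyclopent-2-en-1-ol (not isolated) | CCOC1=CC(O)(c2ccc(C)cc2OCc2ccccc2)CC1
F7 | step 2 | 3-[2-(benzyloxy)-4-methylphenyl]cyclopent-2-en-1-one | Cc1ccc(C2=CC(=O)CC2)c(OCc2ccccc2)c1
F8 | step 4 | lithium (3R)-3-[2-(benzyloxy)-4-methylphenyl]-3-methylcyclopent-1-en-1-olate (not isolated) | Cc1ccc([C@]2(C)CCC(O[Li])=C2)c(OCc2ccccc2)c1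
F9 | step 4 | (2R,3R)-3-[2-(benzyloxy)-4-methylphenyl]-2,3-dimethylcyclopentan-1-one | Cc1ccc([C@]2(C)CCC(=O)[C@@H]2C)c(OCc2ccccc2)c1
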